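A small charge of initiator, 4.4 mol%, stands in the spring run, the dusk run and the new flask, and what changes between them is the coupling partner.

| flask | substrate | coupling partner | initiator | remark | time |
|---|---|---|---|---|---|
| spring | 0.67 M | 0.40 equiv | 4.4 mol% | run made earlier |  |
| dusk | 0.67 M | 0.60 equiv | 4.4 mol% | run made earlier |  |
| flask | 0.67 M | 0.800 equiv | 4.4 mol% |  | 5.0 h |

| run | time / h | substrate / % | target / % |
|---|---|---|---|
| spring | 1.00 | 51.5 | 40.5 |
| spring | 2.00 | 51.8 | 40.5 |
| spring | 3.00 | 52.8 | 41.4 |
| spring | 4.00 | 51.4 | 38.9 |
| spring | 5.00 | 53.6 | 41.9 |
| spring | 6.00 | 51.1 | 41.5 |
| dusk | 0.500 | 33.0 | 60.0 |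
| dusk | 0.833 | 33.3 | 61.5 |
| dusk | 1.33 | 32.0 | 59.4 |
| dusk | 2.00 | 30.2 | 59.9 |
| dusk | 4.00 | 32.6 | 60.0 |
| dusk | 6.00 | 33.7 | 59.3 |

(scatter of a reading: 1 percentage point)

* at 5.0 h, what has stopped the reaction, if anything has (all of the substrate has reacted / it is still moving / the coupling partner has run out first)
* share of the substrate used up at 5.0 h
* target at 5.0 h, in percent of the substrate charged

- the reaction counts as stopped when no species that holds the substrate changes by six tenths of a point or more over the second half of the time

*Have the earlier runs stopped?* I think so. Within their scatter the readings of each look flat from the first, at 1.00 h in the spring run and 0.500 h in the dusk run, so I average each column.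

*What do the averages say?* The spring run holds 52.0% substrate and 40.8% target; the dusk run holds 32.5% and 60.0%. Target over coupling partner reads 1.02 and 1.00, so I count about one target per partner.

*Do substrate and target make up the whole?* No. The spring run is short by 7.18% and the dusk run by 7.52%. A single reading scatters by 1 percentage point, so I read one gap, unmoved by the partner.

*What holds that gap?* Here my reckoning is weakest, since both runs carried the same loading and cannot say. I assume it scales with initiator and define the gap per initiator, the points of substrate missing per point of initiator charged: 1.67, a reading.

*And the new flask?* The ratio gives 80.0% target, and adding the gap gives 87.4% conversion. In the dusk run the target readings stay near 60.0% from 0.500 h on, though a slow drift of [substrate] could hide in the scatter of its readings. The asked time is ten times that first reading, so I expect a stopped flask.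

The forecast says the coupling partner has run out first, with 87.4% conversion and 79.8% target; my target differs from its figure by 0.22 points. Of the gap it says “it is probably tied to the fixed initiator loading”.

The new flask gives the coupling partner has run out first, with 87.7% conversion and 80.0% target, so the forecast stands. At 5.00 h it holds 7.72% chain carrier and 0% of its coupling partner, the limiting reagent, so the gap is substrate still held in the flask. That share over the flask's initiator charge is 1.75, beside the 1.67 read earlier.

    initiator → 2 initiating radical (k = 8.80 × 10⁻⁴ s⁻¹)
    substrate + initiating radical → chain carrier (k = 2200 M⁻¹ s⁻¹)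
    coupling partner + chain carrier → target + initiating radical (k = 18000 M⁻¹ s⁻¹)
    2 initiating radical → ended chains (k = 1.00 × 10⁶ M⁻¹ s⁻¹)
    coupling partner → decomposition product (k = 1.80 × 10⁻⁶ s⁻¹)

In the neighbour flask with 1.1 mol% of initiator, the gap per initiator gives a gap of 1.84%, so 81.9% conversion. The computed neighbour gives 81.7% conversion, 80.0% target and 1.68% chain carrier.

(The runs were generated by integration with made-up constants; the scatter is artificial.)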